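The target is an erythro-(7S,8R) 8-O-4' neolignan. The route rests on cutting the C8–O4' aryl ether and the C7–OH bond together, because the C7 carbinol lies para to the C4 hydroxyl of ring A and next to the aryloxy-bearing C8, exactly the pattern left when water adds to a ring A p-quinone methide. One operation, oxidative cross-coupling of 3-O-benzylcaffeyl alcohol (a 4-hydroxycinnamyl alcohol with O3 masked as its benzyl ether) with dihydroconiferyl alcohol (ring B), joins C8 to O4' and, after water addition, C7 to oxygen, creating both stereocentres without closing a ring. Isomer separation, chiral-phase resolution and hydrogenolysis then deliver the target.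

Key step: step 4

Remark: lignan locants are used (ring A = catechol ring carrying C7, C8, C9; ring B = guaiacyl ring, primed locants); read from its SMILES, the target is the erythro (7S,8R) isomer, (1S,2R) in the systematic name.

Step 1
Reactants: 1 3,4-dihydroxybenzaldehyde
Product: 2 3-(benzyloxy)-4-hydroxybenzaldehyde
Conditions: NaH (2.0 equiv), DMSO, 20 °C; then BnCl (1.0 equiv), 20 °C; dilute aq. HCl work-up
Reagents that add atoms: benzyl chloride, ClCc1ccccc1
Why: Williamson ether synthesis on the catecholate dianion: the O4 phenoxide is delocalised into the para formyl group, so the single equivalent of benzyl chloride should be taken up by the more nucleophilic O3 phenoxide, a known regiochemical preference of such dianions.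

Step 2
Reactants: 2 3-(benzyloxy)-4-hydroxybenzaldehyde; 3 ethyl (triphenyl-λ5-phosphanylidene)acetate
Product: 4 ethyl (E)-3-[3-(benzyloxy)-4-hydroxyphenyl]prop-2-enoate
Conditions: 3 (1.2 equiv), toluene, 90 °C
Reagents that add atoms: none
Why: Wittig olefination with a stabilised ylide, which needs no added base and therefore tolerates the free phenol, and which should give the (E)-cinnamate as is usual for ester-stabilised ylides with aromatic aldehydes.

Step 3
Reactants: 4 ethyl (E)-3-[3-(benzyloxy)-4-hydroxyphenyl]prop-2-enoate
Product: 5 (E)-3-[3-(benzyloxy)-4-hydroxyphenyl]prop-2-en-1-ol (3-O-benzylcaffeyl alcohol)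
Conditions: i-Bu2AlH (4 equiv), toluene, 0 °C; EtOH quench, then aq. potassium sodium tartrate
Reagents that add atoms: none
Why: Reduction of an α,β-unsaturated ester to the allylic alcohol by i-Bu2AlH (two 1,2-hydride deliveries, no conjugate reduction); one equivalent is consumed by the phenol, the benzyl ether and the alkene are inert, and the acid-free work-up spares the acid-sensitive 4-hydroxycinnamyl alcohol.

Step 4
Reactants: 5 (E)-3-[3-(benzyloxy)-4-hydroxyphenyl]prop-2-en-1-ol; 6 dihydroconiferyl alcohol [4-(3-hydroxypropyl)-2-methoxyphenol]
Product: 8 1-[3-(benzyloxy)-4-hydroxyphenyl]-2-[4-(3-hydroxypropyl)-2-methoxyphenoxy]propane-1,3-diol (racemic erythro plus racemic threo), via ring A quinone methide 7 (not isolated)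
Conditions: Ag2O (1.5 equiv), 6 (5 equiv), CH2Cl2–acetone, 20 °C, dark, 5 added by syringe pump over 6 h; filtration; then THF–H2O (1:1), citric acid (pH 3), 20 °C
Reagents that add atoms: water, O
Why: Disilver oxide, a one-electron oxidant, turns both phenols into phenoxyl radicals; the radical of 5 carries spin at C8 through its conjugated side chain and recombines there with O4' of the radical of 6, which leaves ring B aromatic and ring A as the p-quinone methide 7, and water then adds to C7 in a 1,6-conjugate addition that restores the aromatic ring (the closest known reaction type is the dehydrogenative coupling of 4-hydroxycinnamyl alcohols to arylglycerol β-aryl ethers under Ag2O or peroxidase/H2O2). No ring is closed. C8 arises from recombination of two achiral radicals and C7 from attack of water on either face of the planar quinone methide with only weak 1,2-induction from C8, so neither centre is controlled and 8 is expected as racemic erythro plus racemic threo, the erythro pair containing the (7S,8R) isomer. The step needs cross-coupling over homo-coupling and C8–O4' over C8–C5' bonding: the saturated side chain of 6 confines its spin to O4' and the ring, 6 is kept in excess while 5 stays dilute through slow addition, and O-coupling is expected to be favoured in the aprotic medium, although some 8–5' adduct and homo-dimers of 5 must be expected and removed by chromatography. The benzyl ether on O3 keeps ring A from being oxidised to an o-quinone, and since 7 has no phenolic OH it cannot be oxidised further before the silver is filtered off and water is admitted.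

Step 5
Reactants: 8 1-[3-(benzyloxy)-4-hydroxyphenyl]-2-[4-(3-hydroxypropyl)-2-methoxyphenoxy]propane-1,3-diol (racemic erythro plus racemic threo)
Product: 9 (1S,2R)-1-[3-(benzyloxy)-4-hydroxyphenyl]-2-[4-(3-hydroxypropyl)-2-methoxyphenoxy]propane-1,3-diol (erythro; 7S,8R in lignan locants)
Conditions: preparative HPLC, C18 silica, MeCN–H2O (erythro pair from threo pair); then preparative HPLC, amylose tris(3,5-dimethylphenylcarbamate) on silica, hexane–EtOH, 20 °C
Reagents that add atoms: none
Why: No bond is made or broken; this is a chromatographic diastereomer separation followed by chromatographic resolution on a chiral stationary phase, both routine for arylglycerol β-aryl ethers, with the erythro pair to be identified by its H7–H8 coupling constant and carbon shifts and the (7S,8R) enantiomer by comparison of its circular dichroism curve with a calculated one.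

Step 6
Reactants: 9 (1S,2R)-1-[3-(benzyloxy)-4-hydroxyphenyl]-2-[4-(3-hydroxypropyl)-2-methoxyphenoxy]propane-1,3-diol
Product: 10 (1S,2R)-1-(3,4-dihydroxyphenyl)-2-[4-(3-hydroxypropyl)-2-methoxyphenoxy]propane-1,3-diol (target)
Conditions: H2 (1 atm), Pd/C (10 wt% Pd), EtOAc, 20 °C, stopped at full conversion; filtration under argon
Reagents that add atoms: none
Why: Hydrogenolysis of an aryl benzyl ether over palladium on carbon in a neutral solvent is much faster than cleavage of the secondary C7–OH, and the C8–O4' ether has no benzylic carbon on its alkyl side, so the catechol should be released with C7 and C8 untouched.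

Compound list

```
1 | 3,4-dihydroxybenzaldehyde | O=Cc1ccc(O)c(O)c1 | starting material
2 | 3-(benzyloxy)-4-hydroxybenzaldehyde | O=Cc1ccc(O)c(OCc2ccccc2)c1 | intermediate
3 | ethyl (triphenyl-λ5-phosphanylidene)acetate | CCOC(=O)C=P(c1ccccc1)(c1ccccc1)c1ccccc1 | starting material
4 | ethyl (E)-3-[3-(benzyloxy)-4-hydroxyphenyl]prop-2-enoate | CCOC(=O)/C=C/c1ccc(O)c(OCc2ccccc2)c1 | intermediate
5 | (E)-3-[3-(benzyloxy)-4-hydroxyphenyl]prop-2-en-1-ol (3-O-benzylcaffeyl alcohol) | OC/C=C/c1ccc(O)c(OCc2ccccc2)c1 | intermediate
6 | dihydroconiferyl alcohol, 4-(3-hydroxypropyl)-2-methoxyphenol | COc1cc(CCCO)ccc1O | starting material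
7 | 2-(benzyloxy)-4-{3-hydroxy-2-[4-(3-hydroxypropyl)-2-methoxyphenoxy]propylidene}cyclohexa-2,5-dien-1-one, ring A p-quinone methide, racemic at C8, alkene geometry undefined, not isolated | COc1cc(CCCO)ccc1OC(CO)C=C1C=CC(=O)C(OCc2ccccc2)=C1 | intermediate
8 | 1-[3-(benzyloxy)-4-hydroxyphenyl]-2-[4-(3-hydroxypropyl)-2-methoxyphenoxy]propane-1,3-diol, all four stereoisomers (racemic erythro plus racemic threo; stereocentres left undefined in the SMILES) | COc1cc(CCCO)ccc1OC(CO)C(O)c1ccc(O)c(OCc2ccccc2)c1 | intermediate
9 | (1S,2R)-1-[3-(benzyloxy)-4-hydroxyphenyl]-2-[4-(3-hydroxypropyl)-2-methoxyphenoxy]propane-1,3-diol, erythro (7S,8R) | COc1cc(CCCO)ccc1O[C@H](CO)[C@@H](O)c1ccc(O)c(OCc2ccccc2)c1 | intermediate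
10 | (1S,2R)-1-(3,4-dihydroxyphenyl)-2-[4-(3-hydroxypropyl)-2-methoxyphenoxy]propane-1,3-diol, erythro (7S,8R) | COc1cc(CCCO)ccc1O[C@H](CO)[C@@H](O)c1ccc(O)c(O)c1 | target
```

Total step count: 6.
Longest linear sequence: 6 steps (1 → 2 → 4 → 5 → 8 → 9 → 10); 3 and 6 are purchased.

Steps most likely to fail

1. Step 4. Homo-coupling of the cinnamyl radical, bonding at C5' instead of O4', and capture of the quinone methide by excess phenol before water is admitted may all erode the cross-coupling. The fallback sets out from 6 and comes back to the route at 10; it builds the same skeleton by ionic aldol chemistry. Williamson alkylation of the phenol of 6 (ethyl bromoacetate, K2CO3, acetone, 56 °C) should give ethyl 2-[4-(3-hydroxypropyl)-2-methoxyphenoxy]acetate F1. Its alkoxide–enolate (LiN(i-Pr)2, 2.1 equiv, THF, −78 °C; the first equivalent is taken by the 9'-hydroxyl) is added to commercial 3,4-bis(benzyloxy)benzaldehyde to give the aldol adduct ethyl 3-[3,4-bis(benzyloxy)phenyl]-3-hydroxy-2-[4-(3-hydroxypropyl)-2-methoxyphenoxy]propanoate F2, racemic and expected to favour the erythro pair. Reduction of the ester (LiAlH4, THF, 0 °C) should give 1-[3,4-bis(benzyloxy)phenyl]-2-[4-(3-hydroxypropyl)-2-methoxyphenoxy]propane-1,3-diol F3 as a stereoisomer mixture. The separation and resolution of step 5 then provide its (1S,2R) isomer F4, and hydrogenolysis of both benzyl ethers under the conditions of step 6 gives 10.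

2. Step 5. The two erythro enantiomers may overlap on the chiral phase at preparative loading. The fallback sets out from 8 (its erythro racemate from the reversed-phase stage) and comes back at 9; it replaces chromatographic resolution by enzymatic kinetic resolution (Burkholderia cepacia lipase, vinyl acetate, t-BuOMe, 30 °C). The remote 9'-hydroxyl should be acetylated in both enantiomers. Acetylation of the 9-hydroxyl next to C8 should be enantiomer-selective, as in lipase resolutions of primary alcohols with a C2 stereocentre. The phenol and the hindered C7 hydroxyl are not expected to react. After silica gel chromatography the (7S,8R) material is collected either as the (7S,8R) 9'-monoacetate F5 or as the (7S,8R) 9,9'-diacetate F6, depending on which enantiomer the enzyme prefers. Methanolysis (K2CO3, MeOH, 0 °C) returns 9.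

3. Step 1. Regiocontrol in the dianion alkylation may be lost through attack at O4 or double benzylation. The fallback sets out from 1 and comes back at 2; it uses temporary protection of O4. Alkylation of the monoanion, which forms at the more acidic O4–H (allyl bromide, NaHCO3, NaI, DMF, 40 °C), should give 4-(allyloxy)-3-hydroxybenzaldehyde F7. Benzylation of O3 (BnBr, K2CO3, DMF, 20 °C) gives 4-(allyloxy)-3-(benzyloxy)benzaldehyde F8. The allyl group is then transferred to morpholine with catalytic Pd(PPh3)4 (THF, 20 °C) to give 2.

Further compounds

```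
F1 | step 4 | ethyl 2-[4-(3-hydroxypropyl)-2-methoxyphenoxy]acetate | CCOC(=O)COc1ccc(CCCO)cc1OC
F2 | step 4 | ethyl 3-[3,4-bis(benzyloxy)phenyl]-3-hydroxy-2-[4-(3-hydroxypropyl)-2-methoxyphenoxy]propanoate (racemic erythro plus threo; stereocentres undefined) | CCOC(=O)C(Oc1ccc(CCCO)cc1OC)C(O)c1ccc(OCc2ccccc2)c(OCc2ccccc2)c1
F3 | step 4 | 1-[3,4-bis(benzyloxy)phenyl]-2-[4-(3-hydroxypropyl)-2-methoxyphenoxy]propane-1,3-diol (stereoisomer mixture; stereocentres undefined) | COc1cc(CCCO)ccc1OC(CO)C(O)c1ccc(OCc2ccccc2)c(OCc2ccccc2)c1
F4 | step 4 | (1S,2R)-1-[3,4-bis(benzyloxy)phenyl]-2-[4-(3-hydroxypropyl)-2-methoxyphenoxy]propane-1,3-diol | COc1cc(CCCO)ccc1O[C@H](CO)[C@@H](O)c1ccc(OCc2ccccc2)c(OCc2ccccc2)c1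
F5 | step 5 | (7S,8R) 9'-monoacetate of 9 (acetate on the ring B propanol oxygen) | CC(=O)OCCCc1ccc(O[C@H](CO)[C@@H](O)c2ccc(O)c(OCc3ccccc3)c2)c(OC)c1
F6 | step 5 | (7S,8R) 9,9'-diacetate of 9 (acetates on both primary oxygens) | CC(=O)OCCCc1ccc(O[C@H](COC(C)=O)[C@@H](O)c2ccc(O)c(OCc3ccccc3)c2)c(OC)c1
F7 | step 1 | 4-(allyloxy)-3-hydroxybenzaldehyde | C=CCOc1ccc(C=O)cc1O
F8 | step 1 | 4-(allyloxy)-3-(benzyloxy)benzaldehyde | C=CCOc1ccc(C=O)cc1OCc1ccccc1
```
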